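**Plan**

- Locants follow xenicane numbering: C1 (OCH2), O2, C3 (acetal CH), C4, C4a, C5–C10, C11 (=C19H2), C11a; side chain C12 (olefinic CH), C13 (OCH), C14 (CHOH), C15 (CMe2OH); the methyl on C7 is C18.
- Cuts, last to first: the C8–C9 epoxide oxygen (directed epoxidation); O2–C1 (base-mediated pyran closure on a butenolide-derived lactol, because the 2-alkoxy-2,5-dihydrofuran would aromatise to a furan under acid); C4a–C11a (key step); then the lactone C1(=O)–O–C12, C4–C12 (reductive aldol) and C8=C9 (Z-Wittig) of a linear seco acid.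
- Feature that allows the key event: C4a–C11a joins the α-carbon of a carboxyl-level carbon (C11a next to C1) to the allylic terminus of the C4=C12 olefin, so O=C1–C11a–C4a–C4=C12 is the retron of an ester-enolate [3,3] shift. Tying C1 to C12 through oxygen gives a 13-membered lactone whose ring contraction makes the nine-membered carbocycle and both ring-fusion centres at once.
- Forward: three pieces (C12–C15 aldehyde from D-erythronolactone, C1/C9–C11 phosphonium salt from isoprenol, C4a–C8 from (S)-linalool) → seco acid → 13-membered lactone → nine-membered ring → butenolide → lactol → pyran (bicyclic acetal) → epoxide.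
- Stereochemistry: C7 from (S)-linalool; C13 and C14 from D-erythronolactone; temporary C12 by Felkin–Anh addition; C4a and C11a by chirality transfer from C12 through a chair transition state; C3 by the only lactol anomer that can close a chair pyran; C8/C9 by hydroxyl-directed epoxidation syn to 7-OH.

Key step: step 18

**Route**

Step 1
Reactants: 1 2,3-O-isopropylidene-D-erythronolactone
Product: 2 2-[(4R,5R)-5-(hydroxymethyl)-2,2-dimethyl-1,3-dioxolan-4-yl]propan-2-ol
Conditions: MeMgBr (3 equiv), THF, 0 °C → rt; H2O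
Reagents that add atoms: methylmagnesium bromide (C[Mg]Br)
Why: Double Grignard addition to the lactone carbonyl should open the ring to the tertiary alcohol and the primary alcohol, and C13 and C14 come unchanged from the chiral pool.

Step 2
Reactants: 2 diol
Product: 3 bis(triethylsilyl) ether of 2
Conditions: Et3SiOTf (2.5 equiv), 2,6-lutidine, CH2Cl2, −78 → 0 °C
Reagents that add atoms: triethylsilyl triflate (CC[Si](CC)(CC)OS(=O)(=O)C(F)(F)F)
Why: Silyl triflate silylation should cap both the primary and the hindered tertiary hydroxyl.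

Step 3
Reactants: 3 bis(triethylsilyl) ether
Product: 4 (4S,5R)-2,2-dimethyl-5-[2-(triethylsilyloxy)propan-2-yl]-1,3-dioxolane-4-carbaldehyde
Conditions: (COCl)2, DMSO, CH2Cl2, −78 → −40 °C; Et3N, −78 → 0 °C
Reagents that add atoms: none
Why: Under Swern conditions only the primary triethylsilyl ether is cleaved and oxidised to the aldehyde (direct Swern oxidation of a primary silyl ether), and the low temperature should keep the α-stereocenter intact.

Step 4
Reactants: 5 3-methylbut-3-en-1-ol (isoprenol)
Product: 7 3-methylidenepentane-1,5-diol, via isoprenol dianion 6 (not isolated)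
Conditions: n-BuLi (2.2 equiv), TMEDA, Et2O–hexane, 0 °C → rt; (CH2O)n, −78 °C → rt; H2O
Reagents that add atoms: paraformaldehyde, as formaldehyde (C=O)
Why: Alkoxide-directed allylic lithiation at the methyl group followed by hydroxymethylation with formaldehyde (allyl anion alkylation) should give the symmetric diol.

Step 5
Reactants: 7 3-methylidenepentane-1,5-diol
Product: 8 5-(4-methoxybenzyloxy)-3-methylidenepentan-1-ol
Conditions: NaH (1.0 equiv), PMBCl, Bu4NI (cat.), THF–DMF, 0 °C → rt
Reagents that add atoms: 4-methoxybenzyl chloride (COc1ccc(CCl)cc1)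
Why: Statistical Williamson mono-etherification of the symmetric diol, with recovered diol recycled.

Step 6
Reactants: 8 mono-PMB ether
Product: 9 1-{[(5-iodo-3-methylidenepentyl)oxy]methyl}-4-methoxybenzene
Conditions: I2, PPh3, imidazole, CH2Cl2, 0 °C → rt
Reagents that add atoms: iodine (II)
Why: Appel-type iodination of the primary alcohol under neutral conditions leaves the 1,1-disubstituted olefin untouched.

Step 7
Reactants: 9 iodide
Product: 10 [5-(4-methoxybenzyloxy)-3-methylidenepentyl]triphenylphosphonium iodide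
Conditions: PPh3, MeCN, reflux
Reagents that add atoms: triphenylphosphine (c1ccc(cc1)P(c1ccccc1)c1ccccc1)
Why: SN2 quaternisation of triphenylphosphine by the primary iodide.

Step 8
Reactants: 11 (S)-(+)-linalool
Product: 12 (3S)-3,7-dimethyl-3-(triethylsilyloxy)octa-1,6-diene
Conditions: Et3SiOTf, 2,6-lutidine, CH2Cl2, −78 → 0 °C
Reagents that add atoms: triethylsilyl triflate (CC[Si](CC)(CC)OS(=O)(=O)C(F)(F)F)
Why: Silyl triflate silylation of the tertiary allylic alcohol, whose configuration becomes C7 of the target.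

Step 9
Reactants: 12 linalool silyl ether
Product: 13 (4S)-4-methyl-4-(triethylsilyloxy)hex-5-enal
Conditions: O3 (1 equiv), pyridine, CH2Cl2, −78 °C; Me2S
Reagents that add atoms: ozone ([O-][O+]=O)
Why: Chemoselective ozonolysis, since the electron-rich trisubstituted olefin reacts much faster than the hindered vinyl group next to the quaternary carbon.

Step 10
Reactants: 13 aldehyde
Product: 14 (3S)-3-methyl-3-(triethylsilyloxy)hept-1-en-6-yne
Conditions: dimethyl (1-diazo-2-oxopropyl)phosphonate, K2CO3, MeOH, 0 °C → rt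
Reagents that add atoms: dimethyl (1-diazo-2-oxopropyl)phosphonate (COP(=O)(OC)C(=[N+]=[N-])C(C)=O)
Why: Seyferth–Gilbert homologation with the Ohira–Bestmann reagent converts the aldehyde into the terminal alkyne under mild base.

Step 11
Reactants: 14 enyne
Product: 15 (2S)-2-methyl-2-(triethylsilyloxy)hex-5-ynal
Conditions: O3, CH2Cl2, −78 °C; PPh3
Reagents that add atoms: ozone ([O-][O+]=O)
Why: Ozonolysis of the remaining vinyl group, which reacts far faster than the terminal alkyne.

Step 12
Reactants: 10 phosphonium iodide; 15 (2S)-2-methyl-2-(triethylsilyloxy)hex-5-ynal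
Product: 17 (5S,6Z)-11-(4-methoxybenzyloxy)-5-methyl-9-methylidene-5-(triethylsilyloxy)undec-6-en-1-yne, via phosphorus ylide 16 (not isolated)
Conditions: 10, NaN(SiMe3)2, THF, −78 → 0 °C; then 15, −78 °C → rt
Reagents that add atoms: none
Why: Salt-free Wittig olefination of an unstabilised ylide with the α-branched aldehyde should give the Z olefin (C8=C9) through the kinetic cis-oxaphosphetane.

Step 13
Reactants: 17 Z-dienyne
Product: 19 methyl (6S,7Z)-12-(4-methoxybenzyloxy)-6-methyl-10-methylidene-6-(triethylsilyloxy)dodec-7-en-2-ynoate, via lithium acetylide 18 (not isolated)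
Conditions: n-BuLi, THF, −78 °C; ClCO2Me
Reagents that add atoms: methyl chloroformate (COC(=O)Cl)
Why: C-acylation of the lithium acetylide with a chloroformate installs C3 at the carboxyl level.

Step 14
Reactants: 19 ynoate; 4 dioxolane aldehyde
Product: 21 methyl (2Z,6S,7Z)-2-{(R)-[(4R,5R)-2,2-dimethyl-5-(2-triethylsilyloxypropan-2-yl)-1,3-dioxolan-4-yl](hydroxy)methyl}-12-(4-methoxybenzyloxy)-6-methyl-10-methylidene-6-(triethylsilyloxy)dodeca-2,7-dienoate, via vinylalane 20 (not isolated)
Conditions: i-Bu2AlH, N-methylmorpholine N-oxide, THF, 0 °C; 19; then 4, 0 °C → rt; aqueous potassium sodium tartrate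
Reagents that add atoms: none
Why: Syn hydroalumination of the ynoate puts aluminium on the α-carbon (vinylalumination, a reductive aldol route to β-substituted Morita–Baylis–Hillman adducts), so the C5 chain ends up cis to the ester, and Felkin–Anh attack anti to the α-oxygen of the aldehyde should set the temporary carbinol C12 as R.

Step 15
Reactants: 21 hydroxy enoate
Product: 22 methyl (2Z,6S,7Z)-2-{(R)-[(4R,5R)-2,2-dimethyl-5-(2-triethylsilyloxypropan-2-yl)-1,3-dioxolan-4-yl](hydroxy)methyl}-12-hydroxy-6-methyl-10-methylidene-6-(triethylsilyloxy)dodeca-2,7-dienoate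
Conditions: DDQ, CH2Cl2–pH 7 buffer, 0 °C
Reagents that add atoms: none
Why: Oxidative cleavage of the PMB ether by DDQ under buffered conditions spares the silyl ethers, the acetonide and the non-conjugated olefins.

Step 16
Reactants: 22 diol
Product: 24 (5Z,7S,10Z,12R)-12-[(4R,5R)-2,2-dimethyl-5-(2-triethylsilyloxypropan-2-yl)-1,3-dioxolan-4-yl]-12-hydroxy-11-(methoxycarbonyl)-7-methyl-3-methylidene-7-(triethylsilyloxy)dodeca-5,10-dienoic acid, via aldehyde 23 (not isolated)
Conditions: TEMPO (cat.), PhI(OAc)2, CH2Cl2, rt; then NaClO2, NaH2PO4, 2-methylbut-2-ene, t-BuOH–H2O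
Reagents that add atoms: sodium chlorite ([Na+].[O-]Cl=O)
Why: The oxoammonium oxidation is selective for the unhindered primary alcohol over the hindered secondary carbinol, and Pinnick oxidation in the same pot avoids handling the β,γ-unsaturated aldehyde.

Step 17
Reactants: 24 seco acid
Product: 25 methyl (6Z,8S,11Z,13R)-13-[(4R,5R)-2,2-dimethyl-5-(2-triethylsilyloxypropan-2-yl)-1,3-dioxolan-4-yl]-8-methyl-4-methylidene-2-oxo-8-(triethylsilyloxy)-1-oxacyclotrideca-6,11-diene-12-carboxylate (13-membered lactone C1(=O)–O–C12)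
Conditions: 2-methyl-6-nitrobenzoic anhydride, DMAP, CH2Cl2 (1 mM, slow addition), rt
Reagents that add atoms: none
Why: Shiina macrolactonization closes the 13-membered ring with retention at C12, and activation at room temperature should limit isomerisation of the β,γ-unsaturated acid.

Step 18
Reactants: 25 13-membered lactone
Product: 28 (1R,4Z,6S,9S)-9-{(1Z)-2-[(4R,5R)-2,2-dimethyl-5-(2-triethylsilyloxypropan-2-yl)-1,3-dioxolan-4-yl]-1-(methoxycarbonyl)ethenyl}-6-methyl-2-methylidene-6-(triethylsilyloxy)cyclonon-4-ene-1-carboxylic acid, via silyl ketene acetal 26 (not isolated), via trimethylsilyl ester 27 (not isolated)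
Conditions: LiN(iPr)2, Me3SiCl, Et3N, THF–DMPU (4:1), −78 °C; then −78 °C → rt, 45 °C; 1 M HCl, THF
Reagents that add atoms: none
Why: Kinetic deprotonation at C11a, which is α to the lactone carbonyl and allylic to C11=C19, and O-silylation in situ give ketene acetal 26, and on warming a [3,3]-sigmatropic shift across the 13-membered ring forms C4a–C11a as C12–O breaks, the silyl ester 27 being hydrolysed on work-up. The closest known reaction type is the ester-enolate (Ireland) Claisen ring contraction of macrocyclic allylic lactones to 2-alkenylcycloalkanecarboxylic acids. The nine-membered carbocycle closes by transannular bond formation, a four-atom ring contraction in which the seven-carbon tether C5–C11 spans the two termini of a chair six-centre array diequatorially, as in the chair Cope rearrangement of (E,E)-1,5-cyclodienes to trans-1,2-disubstituted rings. C4a (S) is set by chirality transfer from the 12R carbinol, because with C13 equatorial only one face of the C4=C4a olefin can reach C11a, and the same chair gives the new C4=C12 olefin with C13 cis to the ester. C11a (R, trans to C4a) is set by the ketene acetal geometry with C11 trans to the ring oxygen, which enolisation in the presence of DMPU and the extended s-trans lactone conformation of a ring of this size should favour. The step needs chair over boat and silylation ahead of transannular Michael addition of the enolate to the C4=C4a enoate, and the unstrained chair open to a 13-membered ring, the in-situ silyl chloride and the low temperature should secure these.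

Step 19
Reactants: 28 nine-membered acid
Product: 30 primary alcohol from 28 (CO2H at C1 becomes CH2OH; 4aS,7S,11aR unchanged), via mixed carbonic anhydride 29 (not isolated)
Conditions: i-BuOCOCl, N-methylmorpholine, THF, −15 °C; then NaBH4, MeOH, −15 → 0 °C
Reagents that add atoms: none
Why: Activation as the mixed carbonic anhydride and borohydride reduction should convert the acid into the alcohol without touching the conjugated methyl ester (chemoselective acid reduction), the short cold activation guarding C11a.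

Step 20
Reactants: 30 primary alcohol
Product: 31 methanesulfonate of 30
Conditions: MsCl, Et3N, CH2Cl2, 0 °C
Reagents that add atoms: methanesulfonyl chloride (CS(=O)(=O)Cl)
Why: Sulfonylation turns C1 into the electrophile for the later pyran closure.

Step 21
Reactants: 31 mesylate
Product: 32 butenolide: nine-membered ring (4aS,7S,11aR; 8Z olefin; 7-OH; 11-methylidene) bearing CH2OMs on C11a and (5R)-5-[(1R)-1,2-dihydroxy-2-methylpropyl]-2-oxo-2,5-dihydrofuran-3-yl on C4a
Conditions: CSA (cat.), MeOH, 0 °C → rt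
Reagents that add atoms: none
Why: Acid-catalysed methanolysis removes the acetonide and both tertiary silyl ethers, and the freed C13 hydroxyl, held cis to the ester across C4=C12, should lactonise to the γ-lactone in preference to the δ-lactone through O14.

Step 22
Reactants: 32 butenolide triol
Product: 33 14-O-triethylsilyl ether of 32
Conditions: Et3SiCl, imidazole, CH2Cl2, 0 °C
Reagents that add atoms: chlorotriethylsilane (CC[Si](CC)(CC)Cl)
Why: Silyl chloride with imidazole silylates only the secondary C14 hydroxyl, which blocks the six-membered lactol that this hydroxyl could otherwise form after the next step.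

Step 23
Reactants: 33 silylated butenolide
Product: 34 lactol from 33 (lactone C3=O reduced to CH–OH; both anomers)
Conditions: i-Bu2AlH (4 equiv), CH2Cl2, −78 °C; aqueous potassium sodium tartrate; used crude
Reagents that add atoms: none
Why: Half-reduction of the butenolide with the aluminium hydride at low temperature stops at the lactol, and the neutral work-up avoids acid-induced dehydration to a furan.

Step 24
Reactants: 34 lactol mesylate
Product: 35 bicyclic acetal (3S,4aS,7S,8Z,11aR,13R,14R): 8,9-deoxy-14-O-triethylsilyl target with free 7-OH and 15-OH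
Conditions: Cs2CO3, MeCN, 4 Å MS, rt
Reagents that add atoms: none
Why: Intramolecular Williamson etherification (anomeric O-alkylation) of the lactol, the most acidic hydroxyl, closes the pyran by 6-exo-tet displacement of the mesylate, and since the anomers interconvert by ring–chain tautomerism only the one that gives a chair pyran with both nine-membered-ring bonds equatorial should close, which sets C3 as S (H-3 cis to H-4a).

Step 25
Reactants: 35 bicyclic acetal
Product: 36 14-O-triethylsilyl ether of the target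
Conditions: VO(acac)2 (cat.), t-BuOOH, CH2Cl2, 0 °C → rt
Reagents that add atoms: tert-butyl hydroperoxide (CC(C)(C)OO)
Why: Hydroxyl-directed vanadium-catalysed epoxidation should deliver oxygen to the Z C8=C9 olefin on the face syn to the C7 hydroxyl (cis epoxy alcohol, as for medium-ring allylic alcohols), while the methylidene and the dihydrofuran olefin have no allylic hydroxyl and stay intact.

Step 26
Reactants: 36 silyl ether
Product: 37 target, (3S,4aS,7S,8R,9R,11aR,13R,14R)
Conditions: Bu4NF, AcOH (1:1), THF, 0 °C → rt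
Reagents that add atoms: none
Why: Buffered fluoride cleaves the secondary silyl ether without exposing the acetal or the epoxy alcohol to acid.

**Compound list**

1 | 2,3-O-isopropylidene-D-erythronolactone, (3aR,6aR) | O=C1OC[C@H]2OC(C)(C)O[C@@H]12 | starting material
2 | 2-[(4R,5R)-5-(hydroxymethyl)-2,2-dimethyl-1,3-dioxolan-4-yl]propan-2-ol | OC[C@@H]1[C@@H](OC(C)(C)O1)C(C)(C)O | intermediate
3 | bis(triethylsilyl) ether of 2 | CC[Si](CC)(CC)OC[C@@H]1[C@@H](OC(C)(C)O1)C(C)(C)O[Si](CC)(CC)CC | intermediate
4 | (4S,5R)-2,2-dimethyl-5-[2-(triethylsilyloxy)propan-2-yl]-1,3-dioxolane-4-carbaldehyde | O=C[C@@H]1[C@@H](OC(C)(C)O1)C(C)(C)O[Si](CC)(CC)CC | intermediate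
5 | 3-methylbut-3-en-1-ol (isoprenol) | C=C(C)CCO | starting material
6 | isoprenol dianion, lithium 3-(lithiomethyl)but-3-en-1-olate | [Li]CC(=C)CCO[Li] | intermediate (not isolated)
7 | 3-methylidenepentane-1,5-diol | C=C(CCO)CCO | intermediate
8 | 5-(4-methoxybenzyloxy)-3-methylidenepentan-1-ol | COc1ccc(COCCC(=C)CCO)cc1 | intermediate
9 | 1-{[(5-iodo-3-methylidenepentyl)oxy]methyl}-4-methoxybenzene | COc1ccc(COCCC(=C)CCI)cc1 | intermediate
10 | [5-(4-methoxybenzyloxy)-3-methylidenepentyl]triphenylphosphonium iodide | COc1ccc(COCCC(=C)CC[P+](c2ccccc2)(c2ccccc2)c2ccccc2)cc1.[I-] | intermediate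
11 | (S)-(+)-linalool, (3S)-3,7-dimethylocta-1,6-dien-3-ol | C=C[C@@](C)(O)CCC=C(C)C | starting material
12 | (3S)-3,7-dimethyl-3-(triethylsilyloxy)octa-1,6-diene | C=C[C@@](C)(O[Si](CC)(CC)CC)CCC=C(C)C | intermediate
13 | (4S)-4-methyl-4-(triethylsilyloxy)hex-5-enal | C=C[C@@](C)(O[Si](CC)(CC)CC)CCC=O | intermediate
14 | (3S)-3-methyl-3-(triethylsilyloxy)hept-1-en-6-yne | C=C[C@@](C)(O[Si](CC)(CC)CC)CCC#C | intermediate
15 | (2S)-2-methyl-2-(triethylsilyloxy)hex-5-ynal | O=C[C@@](C)(O[Si](CC)(CC)CC)CCC#C | intermediate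
16 | phosphorus ylide from 10 | COc1ccc(COCCC(=C)CC=P(c2ccccc2)(c2ccccc2)c2ccccc2)cc1 | intermediate (not isolated)
17 | (5S,6Z)-11-(4-methoxybenzyloxy)-5-methyl-9-methylidene-5-(triethylsilyloxy)undec-6-en-1-yne | COc1ccc(COCCC(=C)C/C=C\[C@@](C)(O[Si](CC)(CC)CC)CCC#C)cc1 | intermediate
18 | lithium acetylide of 17 | COc1ccc(COCCC(=C)C/C=C\[C@@](C)(O[Si](CC)(CC)CC)CCC#C[Li])cc1 | intermediate (not isolated)
19 | methyl (6S,7Z)-12-(4-methoxybenzyloxy)-6-methyl-10-methylidene-6-(triethylsilyloxy)dodec-7-en-2-ynoate | COc1ccc(COCCC(=C)C/C=C\[C@@](C)(O[Si](CC)(CC)CC)CCC#CC(=O)OC)cc1 | intermediate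
20 | vinylalane, methyl (2E,6S,7Z)-2-(diisobutylalumanyl)-12-(4-methoxybenzyloxy)-6-methyl-10-methylidene-6-(triethylsilyloxy)dodeca-2,7-dienoate | COc1ccc(COCCC(=C)C/C=C\[C@@](C)(O[Si](CC)(CC)CC)CC/C=C(C(=O)OC)/[Al](CC(C)C)CC(C)C)cc1 | intermediate (not isolated)
21 | hydroxy enoate (2Z,6S,7Z; carbinol R; dioxolane 4R,5R), full name in step 14 | COc1ccc(COCCC(=C)C/C=C\[C@@](C)(O[Si](CC)(CC)CC)CC/C=C(C(=O)OC)/[C@@H](O)[C@@H]2[C@@H](OC(C)(C)O2)C(C)(C)O[Si](CC)(CC)CC)cc1 | intermediate
22 | 12-hydroxy analogue of 21 (PMB removed), full name in step 15 | OCCC(=C)C/C=C\[C@@](C)(O[Si](CC)(CC)CC)CC/C=C(C(=O)OC)/[C@@H](O)[C@@H]1[C@@H](OC(C)(C)O1)C(C)(C)O[Si](CC)(CC)CC | intermediate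
23 | aldehyde from 22 (CH2OH becomes CHO) | O=CCC(=C)C/C=C\[C@@](C)(O[Si](CC)(CC)CC)CC/C=C(C(=O)OC)/[C@@H](O)[C@@H]1[C@@H](OC(C)(C)O1)C(C)(C)O[Si](CC)(CC)CC | intermediate (not isolated)
24 | seco acid (5Z,7S,10Z,12R), full name in step 16 | OC(=O)CC(=C)C/C=C\[C@@](C)(O[Si](CC)(CC)CC)CC/C=C(C(=O)OC)/[C@@H](O)[C@@H]1[C@@H](OC(C)(C)O1)C(C)(C)O[Si](CC)(CC)CC | intermediate
25 | 13-membered lactone (6Z,8S,11Z,13R), full name in step 17 | O=C1CC(=C)C/C=C\[C@@](C)(O[Si](CC)(CC)CC)CC/C=C(C(=O)OC)/[C@@H](O1)[C@@H]2[C@@H](OC(C)(C)O2)C(C)(C)O[Si](CC)(CC)CC | intermediate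
26 | (Z)-trimethylsilyl ketene acetal of 25 (C1=C11a, OSiMe3 cis to C11) | C[Si](C)(C)O/C1=C\C(=C)C/C=C\[C@@](C)(O[Si](CC)(CC)CC)CC/C=C(C(=O)OC)/[C@@H](O1)[C@@H]2[C@@H](OC(C)(C)O2)C(C)(C)O[Si](CC)(CC)CC | intermediate (not isolated)
27 | trimethylsilyl ester of 28 | C=C1C/C=C\[C@@](C)(O[Si](CC)(CC)CC)CC[C@H](/C(C(=O)OC)=C/[C@@H]2[C@@H](OC(C)(C)O2)C(C)(C)O[Si](CC)(CC)CC)[C@H]1C(=O)O[Si](C)(C)C | intermediate (not isolated)
28 | nine-membered acid (1R,4Z,6S,9S), full name in step 18 | C=C1C/C=C\[C@@](C)(O[Si](CC)(CC)CC)CC[C@H](/C(C(=O)OC)=C/[C@@H]2[C@@H](OC(C)(C)O2)C(C)(C)O[Si](CC)(CC)CC)[C@H]1C(=O)O | intermediate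
29 | mixed isobutyl carbonic anhydride of 28 | C=C1C/C=C\[C@@](C)(O[Si](CC)(CC)CC)CC[C@H](/C(C(=O)OC)=C/[C@@H]2[C@@H](OC(C)(C)O2)C(C)(C)O[Si](CC)(CC)CC)[C@H]1C(=O)OC(=O)OCC(C)C | intermediate (not isolated)
30 | primary alcohol from 28 (C1 as CH2OH) | C=C1C/C=C\[C@@](C)(O[Si](CC)(CC)CC)CC[C@H](/C(C(=O)OC)=C/[C@@H]2[C@@H](OC(C)(C)O2)C(C)(C)O[Si](CC)(CC)CC)[C@H]1CO | intermediate
31 | methanesulfonate of 30 | C=C1C/C=C\[C@@](C)(O[Si](CC)(CC)CC)CC[C@H](/C(C(=O)OC)=C/[C@@H]2[C@@H](OC(C)(C)O2)C(C)(C)O[Si](CC)(CC)CC)[C@H]1COS(C)(=O)=O | intermediate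
32 | butenolide mesylate with free 7-OH, 14-OH and 15-OH, description in step 21 | C=C1C/C=C\[C@@](C)(O)CC[C@H](C2=C[C@H]([C@@H](O)C(C)(C)O)OC2=O)[C@H]1COS(C)(=O)=O | intermediate
33 | 14-O-triethylsilyl ether of 32 | C=C1C/C=C\[C@@](C)(O)CC[C@H](C2=C[C@H]([C@@H](O[Si](CC)(CC)CC)C(C)(C)O)OC2=O)[C@H]1COS(C)(=O)=O | intermediate
34 | lactol from 33 (C3 as CH–OH, both anomers) | C=C1C/C=C\[C@@](C)(O)CC[C@H](C2=C[C@H]([C@@H](O[Si](CC)(CC)CC)C(C)(C)O)OC2O)[C@H]1COS(C)(=O)=O | intermediate
35 | bicyclic acetal (3S,4aS,7S,8Z,11aR,13R,14R), 8,9-deoxy-14-O-triethylsilyl target | C=C1C/C=C\[C@@](C)(O)CC[C@@H]2C3=C[C@H]([C@@H](O[Si](CC)(CC)CC)C(C)(C)O)O[C@@H]3OC[C@@H]12 | intermediate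
36 | 14-O-triethylsilyl ether of the target | C=C1C[C@H]2O[C@H]2[C@@](C)(O)CC[C@@H]2C3=C[C@H]([C@@H](O[Si](CC)(CC)CC)C(C)(C)O)O[C@@H]3OC[C@@H]12 | intermediate
37 | CNP0281409.2, (3S,4aS,7S,8R,9R,11aR,13R,14R) | C=C1C[C@H]2O[C@H]2[C@@](C)(O)CC[C@@H]2C3=C[C@H]([C@@H](O)C(C)(C)O)O[C@@H]3OC[C@@H]12 | target

**Step count and risks**

Total: 26 steps. Longest linear sequence: 19 steps (11 → 37 through steps 8–26; the branch from 5 through steps 4–7 and 12–26 is equally long).

Steps most likely to fail:

1. Step 18. What may go wrong: enolisation to the other ketene acetal geometry, or passage through a boat-like transition state, would erode or invert the trans relationship at C4a/C11a; transannular Michael addition of unsilylated enolate is a second leak. Fallback, setting out from enyne 14 and aldehyde 4 and coming back at acid 28: the [3,3] shift is run on an open-chain ester and the ring is closed afterwards by olefin metathesis. Enyne 14 would be acylated as in step 13 to vinyl ynoate F1, coupled with 4 as in step 14 to hydroxy enoate F2, and esterified (DCC, DMAP) with 3-methylidenehex-5-enoic acid F3, itself made from diketene and allylmagnesium chloride with NiCl2 as catalyst, to give open-chain ester F4. Ireland–Claisen rearrangement of F4 under the conditions of step 18, where solvent control of ketene acetal geometry and the chair transition state rest on open-chain precedent, should give open-chain acid F5. Ring-closing metathesis of its two monosubstituted olefins (second-generation Grubbs catalyst, dilute CH2Cl2, 40 °C) should then close the nine-membered ring as the Z olefin and arrive at 28.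

2. Step 24. What may go wrong: ring opening of the lactolate to the Z γ-oxido enal, followed by vinylogous enolisation and aromatisation to a furan, or etherification through the open-chain alkoxide. Fallback, setting out from lactol 34 and coming back at 35: the electrophile is activated instead of the nucleophile. Finkelstein exchange (NaI, acetone, rt) would give iodo lactol F6, and silver-assisted anomeric O-alkylation (Ag2O, 4 Å MS, CH2Cl2, dark) should close the pyran without any free alkoxide.

3. Step 14. What may go wrong: slow transfer of the β-substituted vinylalane to the hindered aldehyde, Z to E isomerisation of the vinylalane on warming, or poor facial selectivity at C12. Fallback, setting out from ynoate 19 and coming back at 21: palladium-catalysed syn hydrostannation (Bu3SnH, Pd(PPh3)2Cl2, THF) would give α-stannyl enoate F7, iododestannylation (I2, CH2Cl2, 0 °C) the α-iodo enoate F8 with retention, and Nozaki–Hiyama–Kishi coupling with 4 (CrCl2, NiCl2 cat., DMSO) should give 21 with the usual Felkin preference of alkenylchromium reagents.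

Further compounds
F1 | step 18 | methyl (6S)-6-methyl-6-(triethylsilyloxy)oct-7-en-2-ynoate | C=C[C@@](C)(O[Si](CC)(CC)CC)CCC#CC(=O)OC
F2 | step 18 | methyl (2Z,6S)-2-{(R)-[(4R,5R)-2,2-dimethyl-5-(2-triethylsilyloxypropan-2-yl)-1,3-dioxolan-4-yl](hydroxy)methyl}-6-methyl-6-(triethylsilyloxy)octa-2,7-dienoate | C=C[C@@](C)(O[Si](CC)(CC)CC)CC/C=C(C(=O)OC)/[C@@H](O)[C@@H]1[C@@H](OC(C)(C)O1)C(C)(C)O[Si](CC)(CC)CC
F3 | step 18 | 3-methylidenehex-5-enoic acid | C=CCC(=C)CC(=O)O
F4 | step 18 | 3-methylidenehex-5-enoate ester of F2 at the R carbinol | C=C[C@@](C)(O[Si](CC)(CC)CC)CC/C=C(C(=O)OC)/[C@@H](OC(=O)CC(=C)CC=C)[C@@H]1[C@@H](OC(C)(C)O1)C(C)(C)O[Si](CC)(CC)CC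
F5 | step 18 | open-chain Claisen acid (ring-opened 28 with vinyl on C7 and allyl on C11; 4aS,7S,11aR) | C=C[C@@](C)(O[Si](CC)(CC)CC)CC[C@H](/C(C(=O)OC)=C/[C@@H]1[C@@H](OC(C)(C)O1)C(C)(C)O[Si](CC)(CC)CC)[C@H](C(=C)CC=C)C(=O)O
F6 | step 24 | iodo lactol (34 with CH2I in place of CH2OMs) | C=C1C/C=C\[C@@](C)(O)CC[C@H](C2=C[C@H]([C@@H](O[Si](CC)(CC)CC)C(C)(C)O)OC2O)[C@H]1CI
F7 | step 14 | methyl (2E,6S,7Z)-12-(4-methoxybenzyloxy)-6-methyl-10-methylidene-2-(tributylstannyl)-6-(triethylsilyloxy)dodeca-2,7-dienoate | COc1ccc(COCCC(=C)C/C=C\[C@@](C)(O[Si](CC)(CC)CC)CC/C=C(C(=O)OC)/[Sn](CCCC)(CCCC)CCCC)cc1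
F8 | step 14 | methyl (2E,6S,7Z)-2-iodo-12-(4-methoxybenzyloxy)-6-methyl-10-methylidene-6-(triethylsilyloxy)dodeca-2,7-dienoate | COc1ccc(COCCC(=C)C/C=C\[C@@](C)(O[Si](CC)(CC)CC)CC/C=C(C(=O)OC)/I)cc1
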